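**Plan**

- Cuts (germacrane numbering: C1 furanone ketone, C2=C3 furanone alkene, C4=C5 Z-alkene, C6 ester carbinol, C7, C8 lactone carbinol, C9, C10 quaternary carbon, C11=C13 methylene, C12 lactone carbonyl): first the C6–O ester; then, together, C11–C12 and C7–C8 (the lactone C12–O opens with them); then the furanone O–C3 and C1–C2 bonds.
- Enabling feature: the α-methylene-γ-butyrolactone fused at C7–C8. The unit C7(H)–C11(=C13H2)–C12O2 is what results when CO2 adds to the central carbon of a terminal allene C7=C11=C13 and the resulting allylmetal attacks a C8 aldehyde through C7. The planar furanone ring and the Z C4=C5 alkene hold the two chain ends in a U.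
- Forward order: the furanone ring is made first (acetylide of a C2–C7/C11/C13 enyne–allene plus a C1/C8–C10 lactone, then amine-mediated cyclisation); the ten-membered carbocycle and the lactone ring then form together in one nickel/CO2 step; the epoxy ester is attached last.
- Stereochemistry: C10 from (R)-citramalic acid; C6 from a reagent-controlled propargylboration; C7 and C8 in the key step (chair transition state, control by C6); the epoxide from a Sharpless asymmetric epoxidation; the Z-alkene from commercial (Z)-3-methylpent-2-en-4-yn-1-ol.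

Key step: step 10

Assumption: in step 2 the (S,S)-controller is taken to direct Si-face attack on aldehyde 2; if the sense proves opposite, the (R,R)-controller is used instead.
Remark: 1, 3, 7 and 21 are taken as purchased; nickel-bound 17 is drawn in its η1 form with two DBU ligands.

**Step 1**
Reactants: 1 (2Z)-3-methylpent-2-en-4-yn-1-ol
Product: 2 (2Z)-3-methylpent-2-en-4-ynal
Conditions: MnO2 (excess), CH2Cl2, rt; filtered and used as a solution
Reagents that add atoms: none
Why: Heterogeneous, neutral allylic oxidation with MnO2 should give the enal without touching the alkyne and without Z/E isomerisation; no stereocentre is formed.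

**Step 2**
Reactants: 2 (2Z)-3-methylpent-2-en-4-ynal; 3 tributyl(propa-1,2-dien-1-yl)stannane
Product: 5 (4S,5Z)-6-methylocta-1,2,5-trien-7-yn-4-ol, via B-propargyl diazaborolidine 4 (not isolated)
Conditions: (4S,5S)-2-bromo-4,5-diphenyl-1,3-bis(4-methylbenzenesulfonyl)-1,3,2-diazaborolidine, 3, CH2Cl2, 0 to 23 °C; then 2, −78 °C; pH 7 buffer
Reagents that add atoms: none
Why: SE2′ transmetalation of the allenylstannane gives propargylborane 4, which adds to the aldehyde through a six-membered chair transition state (asymmetric propargylboration) to give only the α-allenyl carbinol, the C2-symmetric bis-sulfonamide controller exposing the Si face of the aldehyde so that C6 is set as 4S.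

**Step 3**
Reactants: 5 (4S,5Z)-6-methylocta-1,2,5-trien-7-yn-4-ol
Product: 6 tert-butyldimethyl{[(4S,5Z)-6-methylocta-1,2,5-trien-7-yn-4-yl]oxy}silane
Conditions: TBSCl, imidazole, DMF, rt
Reagents that add atoms: tert-butyldimethylsilyl chloride CC(C)(C)[Si](C)(C)Cl
Why: Standard silylation of a secondary alcohol (TBS protection) should mask the C6 hydroxyl through the organolithium and nickel steps without touching the stereocentre.

**Step 4**
Reactants: 7 (2R)-2-hydroxy-2-methylbutanedioic acid
Product: 8 2-[(4R)-2,2,4-trimethyl-5-oxo-1,3-dioxolan-4-yl]acetic acid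
Conditions: 2,2-dimethoxypropane, TsOH·H2O (cat.), rt
Reagents that add atoms: 2,2-dimethoxypropane COC(C)(C)OC
Why: Acid-catalysed acetonide formation should engage the α-hydroxy acid as the five-membered dioxolanone and leave only the distal carboxyl free, with the quaternary stereocentre untouched.

**Step 5**
Reactants: 8 2-[(4R)-2,2,4-trimethyl-5-oxo-1,3-dioxolan-4-yl]acetic acid
Product: 10 (3R)-3-hydroxy-3-methyloxolan-2-one, via hydroxyethyl dioxolanone 9 (not isolated)
Conditions: BH3·SMe2, THF, 0 °C to rt; MeOH; then TsOH·H2O (cat.), CH2Cl2, rt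
Reagents that add atoms: none
Why: Borane should reduce the free carboxylic acid chemoselectively beside the dioxolanone, and acid-catalysed translactonisation of 9 (5-exo-trig acyl transfer with loss of acetone) should give the γ-lactone with C10 unchanged.

**Step 6**
Reactants: 10 (3R)-3-hydroxy-3-methyloxolan-2-one
Product: 11 (3R)-3-methyl-3-[(trimethylsilyl)oxy]oxolan-2-one
Conditions: TMSCl, imidazole, DMF, 0 °C to rt
Reagents that add atoms: chlorotrimethylsilane C[Si](C)(C)Cl
Why: Silylation of the tertiary alcohol (TMS ether) should prevent alkoxide formation during the acetylide addition and is removed by the mild acid of step 8.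

**Step 7**
Reactants: 6 tert-butyldimethyl{[(4S,5Z)-6-methylocta-1,2,5-trien-7-yn-4-yl]oxy}silane; 11 (3R)-3-methyl-3-[(trimethylsilyl)oxy]oxolan-2-one
Product: 13 (3R,7Z,9S)-9-[(tert-butyldimethylsilyl)oxy]-1-hydroxy-3,7-dimethyl-3-[(trimethylsilyl)oxy]dodeca-7,10,11-trien-5-yn-4-one, via lithium acetylide 12 (not isolated)
Conditions: n-BuLi, THF, −78 °C; then 11, −78 °C; sat. aq. NH4Cl at −78 °C
Reagents that add atoms: none
Why: Acylation of an acetylide by a lactone: the tetrahedral lithium lactolate should be stable at −78 °C, so a single addition is expected and protonation releases the γ-hydroxy ynone with C6 and C10 untouched.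

**Step 8**
Reactants: 13 (3R,7Z,9S)-9-[(tert-butyldimethylsilyl)oxy]-1-hydroxy-3,7-dimethyl-3-[(trimethylsilyl)oxy]dodeca-7,10,11-trien-5-yn-4-one
Product: 15 (2R)-5-[(2Z,4S)-4-[(tert-butyldimethylsilyl)oxy]hepta-2,5,6-trien-2-yl]-2-(2-hydroxyethyl)-2-methylfuran-3(2H)-one, via diethylamino enone 14 (not isolated)
Conditions: Et2NH, EtOH, rt; then 10% aq. citric acid, THF, rt
Reagents that add atoms: none
Why: Conjugate addition of diethylamine to the ynone gives enaminone 14, and aqueous acid should cleave the tertiary TMS ether and let the freed C10 hydroxyl attack the C3 iminium (5-exo-trig) with loss of the amine, the classical α′-hydroxy ynone to 3(2H)-furanone cyclisation, under conditions chosen to spare the Z C4=C5 alkene, the allene and the TBS ether.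

**Step 9**
Reactants: 15 (2R)-5-[(2Z,4S)-4-[(tert-butyldimethylsilyl)oxy]hepta-2,5,6-trien-2-yl]-2-(2-hydroxyethyl)-2-methylfuran-3(2H)-one
Product: 16 2-[(2R)-5-[(2Z,4S)-4-[(tert-butyldimethylsilyl)oxy]hepta-2,5,6-trien-2-yl]-2-methyl-3-oxo-2,3-dihydrofuran-2-yl]acetaldehyde
Conditions: Dess–Martin periodinane, NaHCO3, CH2Cl2, 0 °C to rt; used without chromatography
Reagents that add atoms: none
Why: Buffered Dess–Martin oxidation should give the aldehyde under non-basic conditions, which avoids β-elimination of the furanone oxygen from this β-alkoxy aldehyde.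

**Step 10**
Reactants: 16 2-[(2R)-5-[(2Z,4S)-4-[(tert-butyldimethylsilyl)oxy]hepta-2,5,6-trien-2-yl]-2-methyl-3-oxo-2,3-dihydrofuran-2-yl]acetaldehyde
Product: 19 (3aR,4R,5Z,10R,11aS)-4-[(tert-butyldimethylsilyl)oxy]-6,10-dimethyl-3-methylidene-3a,4,11,11a-tetrahydro-7,10-epoxycyclodeca[b]furan-2,9(3H,10H)-dione, via allylnickel carboxylate 17 (not isolated), via hydroxy acid 18 (not isolated)
Conditions: Ni(cod)2 (1.5 equiv), DBU (3 equiv), CO2 (1 atm), THF, 0 °C to rt, 16 added slowly to high dilution; 1 M HCl, 0 °C; crude 18, camphorsulfonic acid (cat.), CH2Cl2, rt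
Reagents that add atoms: carbon dioxide O=C=O
Why: Proposed new method: zerovalent nickel ligated by DBU couples CO2 with the terminal allene by oxidative cyclisation, which forms the C11–C12 bond at the central allene carbon and gives the η1/η3-allylnickel carboxylate 17; its γ-carbon C7 then adds to the tethered C8 aldehyde through a six-membered chair transition state (C7–C8 bond), and acid work-up releases hydroxy acid 18, which lactonises. The closest known reaction type is the nickel-mediated sequential addition of CO2 and an aldehyde to a terminal allene, known between separate components and for closing five- and six-membered rings, together with 2-carboxyallyl-metal additions to aldehydes that close germacranolide rings; the extension proposed here is closure of the ten-membered ring. The carbocycle closes by intramolecular carbonyl allylation (10-exo-trig at C8=O, SE2′ at the allyl unit), helped by the planar furanone and the Z C4=C5 alkene, which hold C7 and C8 close; the lactone then closes by 5-exo-trig acyl substitution of the γ-hydroxy acid. C8 relative to C7 follows from the (E)-allylnickel with the C6 chain equatorial in the chair, which gives the anti homoallylic alkoxide and hence the trans-fused lactone (11aS); at C7, H6 eclipses the allyl plane to avoid allylic 1,3-strain with the carboxylate, and the aldehyde, tethered through C5, is delivered to the face anti to the bulky C6 silyloxy group (3aR). The step needs chemoselectivity for the allene over the enone and aldehyde (only the unhindered terminal allene should couple with CO2 at 0 °C), regioselectivity for C7 over C13 (γ-attack of the allylmetal; attack at C13 would need a twelve-membered ring), and suppression of oligomers and of base-induced β-elimination (slow addition to high dilution; DBU held as its CO2 adduct and on nickel).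

**Step 11**
Reactants: 19 (3aR,4R,5Z,10R,11aS)-4-[(tert-butyldimethylsilyl)oxy]-6,10-dimethyl-3-methylidene-3a,4,11,11a-tetrahydro-7,10-epoxycyclodeca[b]furan-2,9(3H,10H)-dione
Product: 20 (3aS,4R,5Z,10R,11aS)-4-hydroxy-6,10-dimethyl-3-methylidene-3a,4,11,11a-tetrahydro-7,10-epoxycyclodeca[b]furan-2,9(3H,10H)-dione
Conditions: HF·pyridine, pyridine, THF, 0 °C to rt
Reagents that add atoms: none
Why: Buffered HF·pyridine should cleave the secondary TBS ether while sparing the α-methylene lactone and the furanone, which a basic fluoride source would endanger; no stereocentre changes (the descriptor at C3a changes by priority only).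

**Step 12**
Reactants: 21 (2E)-2-methylbut-2-en-1-ol
Product: 22 [(2R,3R)-2,3-dimethyloxiran-2-yl]methanol
Conditions: Ti(OiPr)4 (cat.), D-(−)-diethyl tartrate (cat.), t-BuOOH, 4 Å MS, CH2Cl2, −20 °C
Reagents that add atoms: tert-butyl hydroperoxide CC(C)(C)OO
Why: Sharpless asymmetric epoxidation of the E-trisubstituted allylic alcohol with the D-(−)-tartrate ligand should deliver oxygen to the face that gives the (2R,3R)-epoxy alcohol, setting both epoxide stereocentres under catalyst control.

**Step 13**
Reactants: 22 [(2R,3R)-2,3-dimethyloxiran-2-yl]methanol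
Product: 24 (2S,3R)-2,3-dimethyloxirane-2-carboxylic acid, via epoxy aldehyde 23 (not isolated)
Conditions: TEMPO (cat.), PhI(OAc)2, MeCN/H2O, rt
Reagents that add atoms: water O
Why: TEMPO-catalysed oxidation should take the primary alcohol through aldehyde 23 and its hydrate to the acid under near-neutral conditions that leave the epoxide and its stereocentres intact (the C2 descriptor changes by priority only).

**Step 14**
Reactants: 20 (3aS,4R,5Z,10R,11aS)-4-hydroxy-6,10-dimethyl-3-methylidene-3a,4,11,11a-tetrahydro-7,10-epoxycyclodeca[b]furan-2,9(3H,10H)-dione; 24 (2S,3R)-2,3-dimethyloxirane-2-carboxylic acid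
Product: 26 (3aR,4R,5Z,10R,11aS)-6,10-dimethyl-3-methylidene-2,9-dioxo-2,3,3a,4,9,10,11,11a-octahydro-7,10-epoxycyclodeca[b]furan-4-yl (2S,3R)-2,3-dimethyloxirane-2-carboxylate, via mixed anhydride 25 (not isolated)
Conditions: 24, 2,4,6-trichlorobenzoyl chloride, Et3N, toluene, rt; then 20, DMAP, toluene, rt
Reagents that add atoms: none
Why: Yamaguchi esterification: DMAP should attack mixed anhydride 25 at the less hindered epoxy-acyl carbonyl, and the acylpyridinium should acylate the hindered C6 alcohol with retention at C6 and without touching the epoxide stereocentres.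

**Compound list**

1 | (2Z)-3-methylpent-2-en-4-yn-1-ol | C#C/C(C)=C\CO | starting material
2 | (2Z)-3-methylpent-2-en-4-ynal | C#C/C(C)=C\C=O | intermediate
3 | tributyl(propa-1,2-dien-1-yl)stannane | C=C=C[Sn](CCCC)(CCCC)CCCC | starting material
4 | (4S,5S)-4,5-diphenyl-2-(prop-2-yn-1-yl)-1,3-bis(4-methylbenzenesulfonyl)-1,3,2-diazaborolidine | C#CCB1N(S(=O)(=O)c2ccc(C)cc2)[C@@H](c2ccccc2)[C@H](c2ccccc2)N1S(=O)(=O)c1ccc(C)cc1 | intermediate
5 | (4S,5Z)-6-methylocta-1,2,5-trien-7-yn-4-ol | C#C/C(C)=C\[C@@H](O)C=C=C | intermediate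
6 | tert-butyldimethyl{[(4S,5Z)-6-methylocta-1,2,5-trien-7-yn-4-yl]oxy}silane | C#C/C(C)=C\[C@@H](O[Si](C)(C)C(C)(C)C)C=C=C | intermediate
7 | (2R)-2-hydroxy-2-methylbutanedioic acid ((R)-citramalic acid) | OC(=O)C[C@@](C)(O)C(=O)O | starting material
8 | 2-[(4R)-2,2,4-trimethyl-5-oxo-1,3-dioxolan-4-yl]acetic acid | OC(=O)C[C@@]1(C)OC(C)(C)OC1=O | intermediate
9 | (5R)-5-(2-hydroxyethyl)-2,2,5-trimethyl-1,3-dioxolan-4-one | OCC[C@@]1(C)OC(C)(C)OC1=O | intermediate
10 | (3R)-3-hydroxy-3-methyloxolan-2-one | O=C1OCC[C@@]1(C)O | intermediate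
11 | (3R)-3-methyl-3-[(trimethylsilyl)oxy]oxolan-2-one | O=C1OCC[C@@]1(C)O[Si](C)(C)C | intermediate
12 | {(3Z,5S)-5-[(tert-butyldimethylsilyl)oxy]-3-methylocta-3,6,7-trien-1-yn-1-yl}lithium | [Li]C#C/C(C)=C\[C@@H](O[Si](C)(C)C(C)(C)C)C=C=C | intermediate
13 | (3R,7Z,9S)-9-[(tert-butyldimethylsilyl)oxy]-1-hydroxy-3,7-dimethyl-3-[(trimethylsilyl)oxy]dodeca-7,10,11-trien-5-yn-4-one | OCC[C@@](C)(O[Si](C)(C)C)C(=O)C#C/C(C)=C\[C@@H](O[Si](C)(C)C(C)(C)C)C=C=C | intermediate
14 | (3R,5E,7Z,9S)-9-[(tert-butyldimethylsilyl)oxy]-6-(diethylamino)-1-hydroxy-3,7-dimethyl-3-[(trimethylsilyl)oxy]dodeca-5,7,10,11-tetraen-4-one | OCC[C@@](C)(O[Si](C)(C)C)C(=O)/C=C(/N(CC)CC)\C(C)=C/[C@@H](O[Si](C)(C)C(C)(C)C)C=C=C | intermediate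
15 | (2R)-5-[(2Z,4S)-4-[(tert-butyldimethylsilyl)oxy]hepta-2,5,6-trien-2-yl]-2-(2-hydroxyethyl)-2-methylfuran-3(2H)-one | OCC[C@@]1(C)OC(=CC1=O)/C(C)=C\[C@@H](O[Si](C)(C)C(C)(C)C)C=C=C | intermediate
16 | 2-[(2R)-5-[(2Z,4S)-4-[(tert-butyldimethylsilyl)oxy]hepta-2,5,6-trien-2-yl]-2-methyl-3-oxo-2,3-dihydrofuran-2-yl]acetaldehyde | O=CC[C@@]1(C)OC(=CC1=O)/C(C)=C\[C@@H](O[Si](C)(C)C(C)(C)C)C=C=C | intermediate
17 | bis(DBU) nickelalactone of 16 (divalent nickel; ring Ni–O–C12(=O)–C11–C13H2, exocyclic C11=C7 alkylidene, C6 and C10 as in 16; η1 form of the allylnickel carboxylate) | O=C1O[Ni-2]([N+]2=C3CCCCCN3CCC2)([N+]2=C3CCCCCN3CCC2)C/C1=C/[C@H](O[Si](C)(C)C(C)(C)C)/C=C(C)\C4=CC(=O)[C@@](C)(CC=O)O4 | intermediate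
18 | 2-[(2Z,4R,5R,6S,8R)-4-[(tert-butyldimethylsilyl)oxy]-6-hydroxy-2,8-dimethyl-9-oxo-11-oxabicyclo[6.2.1]undeca-1(10),2-dien-5-yl]prop-2-enoic acid | OC(=O)C(=C)[C@@H]1[C@@H](O)C[C@@]2(C)OC(=CC2=O)/C(C)=C\[C@H]1O[Si](C)(C)C(C)(C)C | intermediate
19 | (3aR,4R,5Z,10R,11aS)-4-[(tert-butyldimethylsilyl)oxy]-6,10-dimethyl-3-methylidene-3a,4,11,11a-tetrahydro-7,10-epoxycyclodeca[b]furan-2,9(3H,10H)-dione | C=C1C(=O)O[C@H]2C[C@@]3(C)OC(=CC3=O)/C(C)=C\[C@@H](O[Si](C)(C)C(C)(C)C)[C@H]12 | intermediate
20 | (3aS,4R,5Z,10R,11aS)-4-hydroxy-6,10-dimethyl-3-methylidene-3a,4,11,11a-tetrahydro-7,10-epoxycyclodeca[b]furan-2,9(3H,10H)-dione | C=C1C(=O)O[C@H]2C[C@@]3(C)OC(=CC3=O)/C(C)=C\[C@@H](O)[C@H]12 | intermediate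
21 | (2E)-2-methylbut-2-en-1-ol | C/C=C(\C)CO | starting material
22 | [(2R,3R)-2,3-dimethyloxiran-2-yl]methanol | OC[C@@]1(C)O[C@@H]1C | intermediate
23 | (2S,3R)-2,3-dimethyloxirane-2-carbaldehyde | O=C[C@@]1(C)O[C@@H]1C | intermediate
24 | (2S,3R)-2,3-dimethyloxirane-2-carboxylic acid | OC(=O)[C@@]1(C)O[C@@H]1C | intermediate
25 | (2S,3R)-2,3-dimethyloxirane-2-carboxylic 2,4,6-trichlorobenzoic anhydride | O=C(OC(=O)[C@@]1(C)O[C@@H]1C)c1c(Cl)cc(Cl)cc1Cl | intermediate
26 | (3aR,4R,5Z,10R,11aS)-6,10-dimethyl-3-methylidene-2,9-dioxo-2,3,3a,4,9,10,11,11a-octahydro-7,10-epoxycyclodeca[b]furan-4-yl (2S,3R)-2,3-dimethyloxirane-2-carboxylate | C=C1C(=O)O[C@H]2C[C@@]3(C)OC(=CC3=O)/C(C)=C\[C@@H](OC(=O)[C@@]3(C)O[C@@H]3C)[C@H]12 | target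

**Step count and risks**

Total step count: 14. Longest linear sequence: 9 steps (steps 1–3, 7–11 and 14; equally steps 4–11 and 14).

Steps most likely to fail:

1. Step 10 (proposed new method). What may go wrong: base-induced β-elimination of the furanone oxygen from the β-alkoxy aldehyde before the allylation, intermolecular allylation leading to oligomers, or attack on the wrong face at C7/C8.

2. Step 2. What may go wrong: insufficient or reversed facial selectivity in the propargylboration of the Z-enynal, or propargyl/allenyl transposition giving the homopropargylic alcohol. The fallback sets out from 2 and comes back at 5, with the stereocentre set by a reduction of known sense. Addition of lithiated 3-chloroprop-1-yne (n-BuLi, THF, −78 °C) to 2 gives the racemic chloro-ynol F1; MnO2 oxidation gives the ynone F2; Midland reduction with R-Alpine-Borane (from (+)-α-pinene; the alkynyl group acts as the small substituent) gives the (R)-propargylic alcohol F3; hydroxyl-directed SN2′ reduction with LiAlH4 (Et2O, 0 °C), with loss of chloride, gives allenol 5.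

3. Step 7. What may go wrong: incomplete or double addition of the acetylide to the hindered α-silyloxy lactone, or silyl migration in the lactolate. The fallback sets out from 10 and comes back at 13, replacing the lactone by a Weinreb amide as acyl donor. Aminolysis of 10 (MeNH(OMe)·HCl, AlMe3, CH2Cl2) gives the dihydroxy Weinreb amide F4; bis-silylation (TMSCl, imidazole) gives F5; addition of acetylide 12 (THF, −78 °C) gives the bis-TMS ynone F6; selective cleavage of the primary TMS ether (citric acid, MeOH, 0 °C) gives 13.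

**Further compounds**

F1 | step 2 | racemic (3Z)-8-chloro-3-methyloct-3-en-1,6-diyn-5-ol | C#C/C(C)=C\C(O)C#CCCl
F2 | step 2 | (3Z)-8-chloro-3-methyloct-3-en-1,6-diyn-5-one | C#C/C(C)=C\C(=O)C#CCCl
F3 | step 2 | (3Z,5R)-8-chloro-3-methyloct-3-en-1,6-diyn-5-ol | C#C/C(C)=C\[C@@H](O)C#CCCl
F4 | step 7 | (2R)-2,4-dihydroxy-N-methoxy-N,2-dimethylbutanamide | CON(C)C(=O)[C@](C)(O)CCO
F5 | step 7 | (2R)-N-methoxy-N,2-dimethyl-2,4-bis[(trimethylsilyl)oxy]butanamide | CON(C)C(=O)[C@](C)(O[Si](C)(C)C)CCO[Si](C)(C)C
F6 | step 7 | (3R,7Z,9S)-9-[(tert-butyldimethylsilyl)oxy]-3,7-dimethyl-1,3-bis[(trimethylsilyl)oxy]dodeca-7,10,11-trien-5-yn-4-one | C[Si](C)(C)OCC[C@@](C)(O[Si](C)(C)C)C(=O)C#C/C(C)=C\[C@@H](O[Si](C)(C)C(C)(C)C)C=C=C
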